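## Structural features

Target 23 is a diaryl ether: two benzene rings joined only through one oxygen, from C2 of ring A to C2' of ring B. It has no further ring and no stereocenter, so no configuration has to be set and no stereocenters stand next to each other. Ring A carries five substituents (C1 CO2H, C2 ether O, C3 OH, C4 Cl, C5 OMe, C6 H). Ring B is an orsellinic acid unit (C1' CO2H, C2' ether O, C4' CH3, C6' OH). The ether oxygen is crowded: on ring A it lies between the C1 carboxyl and the C3 oxygen, on ring B next to the C1' carboxyl. Both rings are electron-rich, the least favourable case for SNAr or copper-mediated etherification. Fragile points are: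

- the aryl chloride, which rules out hydrogenolytic debenzylation;
- the single methyl ether at C5, which must outlast the final deprotection;
- the 2,6-dioxygenated benzoic acid of ring B, which decarboxylates in hot acid;
- the free phenols, which are oxidation-prone, so the ring A carboxyl must be at its final oxidation level before they are released.

The real difficulty is twofold: the hindered C2–O–C2' bond, and a ring A pattern in which chlorine sits between two oxygens that must be told apart (free OH at C3, OMe at C5). The key step uses the three contiguous carbons C6' (O), C1' (CO2H) and C2' (O) of ring B. This is the footprint of a 3-alkoxyaryne spanning C1'–C2' that takes the ring A oxygen at C2', the carbon remote from the C6' alkoxy group, and CO2 at C1'.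

## Logic of the disconnections

23 ⇒ 22. The two O–benzyl bonds at C3–O and C6'–O are the last to be cut in the forward sense. Both phenols carry the same mask so that one Lewis-acid operation ends the synthesis, and they stay inert through the oxidation and the coupling. The demand is a cleavage that spares C4–Cl and C5–OMe and does not C-benzylate the rings, hence no hydrogenolysis.

22 ⇒ 21 ⇒ 20. The C1 carboxyl is traced back to a CH2OH group and then to its silyl ether (O–Si bond). The reason is that C1 must offer no electrophilic carbon during the coupling. The gain is that 20 carries one free acid only. The demands are an oxidation that neither chlorinates the rings nor attacks benzyl ethers, and a desilylation that tolerates a free acid.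

20 ⇒ 8 + 16 + 17. The bonds cut are O–C2' and C1'–CO2H. They lie on neighbouring carbons next to the C6' oxygen, which is the aryne pattern. Cutting here avoids an etherification between two hindered, electron-rich arenes and brings in the ring B carboxyl without a separate step. The gain is two arenes of similar size plus 17. The demands are site-selective addition to the unsymmetrical aryne, a preformed phenolate in a proton-free medium rich in 17, and a ring A partner without a carbonyl group.

8 ⇒ 7 ⇒ 6 ⇒ 5. After the O–Si bond, the ring-to-carbon bond at C1 is cut (alcohol back to aldehyde, aldehyde back to C–H). C1 is the only open position ortho to the C2 hydroxyl, so an ortho-specific formylation has no choice of site. The gain is a tetrasubstituted benzene. The demands are ortho-specific C–C bond formation and silylation of the primary alcohol in preference to the phenol.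

5 ⇒ 3 (through 4) ⇒ 2 ⇒ 1. The C2–O bond is traced to a C2–CHO bond (aryl migration to oxygen), then the O–benzyl bond and the formyl C–C bond are cut. The formyl group marks the carbon that becomes the C2 hydroxyl and lets the original phenol oxygen (the future C3–O) be benzylated before the new phenol appears. The two neighbouring oxygens are thus differentiated without any selective protection. The gain is arrival at 1, in which chlorine already lies between the two oxygens, so no chlorination regiochemistry has to be solved. The demands are aryl and not hydride migration in the peracid step, and formylation at the single free ortho site of 1.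

16 ⇒ 14 (through 15) ⇒ 11 ⇒ 10 ⇒ 9. The bonds cut are O–S of the triflate, C–Si at the carbon between the two oxygens, the carbamate C–O bond and one O–benzyl bond. The carbon between two oxygen substituents is the most acidic ring position, and the carbamate is both the directing group and the latent triflate. The gain is the symmetric diol 9. The demands are mono-etherification of one of two equivalent hydroxyls, and ring lithiation that outruns deprotonation at the benzylic CH2.

## Other disconnections considered

Alternative 1: Ring A from a diene and a nitroalkene.
- Cut: C1–C2 and C5–C6 of ring A, so that ring A is assembled from a four-carbon diene that already carries the ether oxygen and a two-carbon dienophile.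
- Forward key step: the Z-configured diene A2 would undergo a Diels–Alder reaction with methyl (E)-3-nitroacrylate A3. A2 has the ring B aryloxy group (as a benzodioxinone) at C2, a silyl enol ether at C3, chlorine at C4 and a ketene dimethyl acetal at C5. The nitro group fixes the orientation (C2 to the ester-bearing carbon). Loss of HNO2 and methanol and desilylation would give A1.
- In favour: the whole substitution pattern of ring A, chlorine included, would be set in one step. The crowded ether bond is never made between two arenes but by O-alkylation of a ring B phenol. A1 is two hydrolyses from 23, without oxidation or benzyl ethers.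
- Against: A2 is a pentasubstituted, moisture-sensitive ketene acetal. Its preparation from an α-chloro-γ-aryloxy β-keto ester needs two successive enolisations with control of geometry. Substituents on all four carbons and the gem-dimethoxy terminus disfavour the s-cis conformer. The aryloxy donor on the nucleophilic terminus C2 works against the ketene-acetal polarisation. A3 is prone to polymerisation and conjugate addition. After cycloaddition the acidic C1–H could expel aryloxide from C2 as well as nitrite from C6, which would lose the ether altogether.
- Comparison on structure: it builds the harder ring de novo, whereas the chosen plan starts from both rings preformed and places each substituent at a forced site.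
- Comparison on mechanism: it is pericyclic and its reaction class is precedented. On that count it is the better of the two, although its particular diene is no less speculative than the aryne step.
- Comparison on step economy: after the key step it is better (two steps against three), and overall about equal. Its risk sits in making and handling A2, for which no simple detour exists, whereas the chosen plan has a known two-step detour.

Alternative 2: Ring A as a cyclohexane-1,3-dione.
- Cut: C1–C2 and C3–C4 of ring A at the cyclohexane-1,3-dione oxidation level.
- Forward key step: the lithium enolate of the aryloxyacetate A5 would add to methyl (E)-4-oxopent-2-enoate A6 at the carbon β to the ketone (C1–C2). NaOMe would then drive Dieckmann closure of the methyl ketone onto the aryloxyacetate ester (C3–C4) to give the trans dione A4.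
- In favour: the inputs are cheap and acyclic. The ether bond again comes from a simple O-alkylation. Chlorine can later be placed at C4 between the two carbonyls, the most nucleophilic carbon of a 1,3-dione. In the placement of chlorine it equals the chosen plan, where the halogen is bought in place.
- Against: A4 is far from 23. Chlorination, dehydrogenation to the arene, O-methylation of one of two enol oxygens, acetal hydrolysis, oxidation of the ring B aldehyde, saponification and debenzylation still follow. The two stereocenters of A4 are made only to be destroyed. The enolate of A5 can self-condense or add 1,2 to the ketone, and the Michael adduct can revert under NaOMe. Aromatisation of a chlorinated dione that carries a β-aryloxy group risks loss of the aryloxide.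
- Comparison on structure: it solves the ether problem as well as the chosen plan does, by a different means.
- Comparison on mechanism: it uses only classical enolate chemistry, which is better precedented than the aryne step.
- Comparison on step economy: it is clearly worse, with about twice as many operations after the key step, and it needs regiocontrol in the mono-methylation that the chosen plan avoids.

Alternative 3: Ring B by benzannulation.
- Cut: C6'–C1', C2'–C3' and C5'–C6' of ring B.
- Forward key step: heating 3-methylcyclobut-2-en-1-one A8 with the ring A aryl alkynyl ether A9 would run a Danheiser benzannulation. Four-electron ring opening gives a vinylketene, ketene–alkyne [2+2] cycloaddition follows, then a second ring opening and six-electron electrocyclisation. The product would be phenol A7 with the C6' hydroxyl free.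
- In favour: the substitution pattern of ring B follows from the mechanism and not from aryne distortion. The C6' oxygen needs no protecting group. Benzannulation of alkynyl ethers is a known reaction class, so on precedent this key step is better than the chosen one.
- Against: A9 must be made from 8 of the chosen route, so nothing is saved on ring A. Its preparation needs strong base on a substrate with an aryl chloride and benzyl ethers. The hindered phenolate must still form a C–O bond, so the steric problem is moved and not removed. Aryl alkynyl ethers are thermally labile and A8 is volatile. In A7 both carboxyls are still CH2OSi groups, so two benzylic oxidations are needed beside a free phenol that would probably have to be protected first.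
- Comparison on structure: it builds ring B and places the ether in one event, as the chosen plan does, but with the ring B carboxyl at a lower oxidation level.
- Comparison on mechanism: it is thermal, neutral and free of the protonation problem of an aryl anion, which makes it equal or better there.
- Comparison on step economy: it is worse by roughly four to five operations.

Key step: step 11

Remarks on the chemistry:
- Assumption: 2-chloro-3-methoxyphenol (1) is taken as a catalogue compound; if supply failed, one O-methylation of 2-chlororesorcinol would give it.
- An entry to 8 by chlorinating a 3,5-dihydroxybenzoate was set aside. Electrophilic chlorination of such resorcinol esters favours the positions next to the ester over the carbon between the hydroxyls, and a statistical mono-methylation would follow. In the route below, chlorine is in place from the start and every later substituent enters at the only open position.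
- For the coupling, the phenolate is preformed with KH and the medium is THF. A carbonate base would leave a proton donor in the flask, and acetonitrile is itself a proton donor towards aryl anions.

## Route

Step 1
Reactants: 1 2-chloro-3-methoxyphenol
Product: 2 3-chloro-2-hydroxy-4-methoxybenzaldehyde
Conditions: MgCl2, Et3N, (CH2O)n, MeCN, reflux; aq. HCl
Reagents that add atoms: paraformaldehyde (as formaldehyde), C=O
Why: Magnesium-mediated ortho-formylation (Casnati–Skattebøl reaction): the magnesium phenolate delivers formaldehyde only to an ortho carbon, one ortho site is blocked by chlorine, and the open one is also para to the methoxy group; a second formaldehyde oxidises the benzylic alkoxide by hydride transfer.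

Step 2
Reactants: 2 3-chloro-2-hydroxy-4-methoxybenzaldehyde
Product: 3 2-(benzyloxy)-3-chloro-4-methoxybenzaldehyde
Conditions: BnBr, K2CO3, DMF, 60 °C
Reagents that add atoms: benzyl bromide, BrCc1ccccc1
Why: Williamson etherification; the chelated, flanked phenol needs the polar solvent and mild heating but the molecule has no competing nucleophilic site.

Step 3
Reactants: 3 2-(benzyloxy)-3-chloro-4-methoxybenzaldehyde
Product: 5 2-(benzyloxy)-3-chloro-4-methoxyphenol, via aryl formate 4 (not isolated)
Conditions: mCPBA, CH2Cl2, 0 °C to rt; then K2CO3, MeOH, rt
Reagents that add atoms: mCPBA, OOC(=O)c1cccc(Cl)c1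
Why: Baeyer–Villiger oxidation of an electron-rich benzaldehyde (Dakin-type): the aryl group, activated by the ortho benzyloxy and para methoxy donors, migrates in preference to hydrogen, and methanolysis of formate 4 releases the phenol at the former formyl carbon.

Step 4
Reactants: 5 2-(benzyloxy)-3-chloro-4-methoxyphenol
Product: 6 3-(benzyloxy)-4-chloro-2-hydroxy-5-methoxybenzaldehyde
Conditions: MgCl2, Et3N, (CH2O)n, THF, reflux; aq. HCl
Reagents that add atoms: paraformaldehyde (as formaldehyde), C=O
Why: Second magnesium-mediated ortho-formylation; the phenol of 5 has a single unsubstituted ortho carbon, so the formyl group can only enter at the future C1.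

Step 5
Reactants: 6 3-(benzyloxy)-4-chloro-2-hydroxy-5-methoxybenzaldehyde
Product: 7 2-(benzyloxy)-3-chloro-6-(hydroxymethyl)-4-methoxyphenol
Conditions: NaBH4, THF/MeOH, 0 °C; aq. NH4Cl
Reagents that add atoms: none
Why: Borohydride reduction of an aryl aldehyde; chloride, benzyl ether and free phenol are inert, and the near-neutral work-up avoids ionisation of the ortho-hydroxybenzyl alcohol.

Step 6
Reactants: 7 2-(benzyloxy)-3-chloro-6-(hydroxymethyl)-4-methoxyphenol
Product: 8 2-(benzyloxy)-6-({[tert-butyl(dimethyl)silyl]oxy}methyl)-3-chloro-4-methoxyphenol
Conditions: TBSCl (1.05 equiv), imidazole, CH2Cl2, 0 °C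
Reagents that add atoms: tert-butyldimethylsilyl chloride, CC(C)(C)[Si](C)(C)Cl
Why: Silylation of the unhindered primary alcohol should be faster than that of the phenol, which is flanked on both sides and hydrogen-bonded; any aryl silyl ether formed would be cleaved selectively by K2CO3 in MeOH.

Step 7
Reactants: 9 orcinol (5-methylbenzene-1,3-diol)
Product: 10 3-(benzyloxy)-5-methylphenol
Conditions: 9 (3 equiv), BnBr (1 equiv), K2CO3, DMF, rt
Reagents that add atoms: benzyl bromide, BrCc1ccccc1
Why: Williamson mono-etherification of a symmetric diol; the excess of 9 biases the statistical outcome toward the mono-ether, and unreacted 9 is removed by aqueous extraction and reused.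

Step 8
Reactants: 10 3-(benzyloxy)-5-methylphenol
Product: 11 3-(benzyloxy)-5-methylphenyl propan-2-ylcarbamate
Conditions: i-PrNCO, Et3N (cat.), CH2Cl2, rt
Reagents that add atoms: isopropyl isocyanate, CC(C)N=C=O
Why: Base-catalysed addition of the phenol to the isocyanate gives the secondary carbamate that serves as directing group and as a mask removable under mild base.

Step 9
Reactants: 11 3-(benzyloxy)-5-methylphenyl propan-2-ylcarbamate
Product: 14 3-(benzyloxy)-5-methyl-2-(trimethylsilyl)phenyl propan-2-ylcarbamate, via N-silyl carbamate 12 (not isolated), via N-silyl C-silyl carbamate 13 (not isolated)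
Conditions: TBSOTf, TMEDA, Et2O, 0 °C to rt; n-BuLi, TMEDA, −78 °C; TMSCl, −78 °C to rt; aq. NaHSO4
Reagents that add atoms: chlorotrimethylsilane, C[Si](C)(C)Cl; TBSOTf, CC(C)(C)[Si](C)(C)OS(=O)(=O)C(F)(F)F (its silyl group stays only in 12 and 13)
Why: Directed ortho-metalation: in-flask N-silylation removes the acidic N–H, the silylated carbamate and the benzyloxy group jointly direct lithiation to the carbon between them, and chlorotrimethylsilane traps the aryllithium at −78 °C before an anionic Fries shift can occur; the acidic work-up hydrolyses the N–Si bond.

Step 10
Reactants: 14 3-(benzyloxy)-5-methyl-2-(trimethylsilyl)phenyl propan-2-ylcarbamate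
Product: 16 3-(benzyloxy)-5-methyl-2-(trimethylsilyl)phenyl trifluoromethanesulfonate, via silyl phenol 15 (not isolated)
Conditions: DBU, Et2NH, MeCN, 40 °C; then PhNTf2, rt
Reagents that add atoms: N-phenylbis(trifluoromethanesulfonimide), O=S(=O)(N(c1ccccc1)S(=O)(=O)C(F)(F)F)C(F)(F)F
Why: Base-induced E1cB cleavage of the secondary carbamate (loss of the isocyanate, which Et2NH captures) frees the phenolate, which is sulfonylated in the same flask by PhNTf2; the basic, non-aqueous medium spares the aryl–silicon bond, which is prone to protodesilylation.

Step 11
Reactants: 8 2-(benzyloxy)-6-({[tert-butyl(dimethyl)silyl]oxy}methyl)-3-chloro-4-methoxyphenol; 16 3-(benzyloxy)-5-methyl-2-(trimethylsilyl)phenyl trifluoromethanesulfonate; 17 carbon dioxide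
Product: 20 2-(benzyloxy)-6-[2-(benzyloxy)-6-({[tert-butyl(dimethyl)silyl]oxy}methyl)-3-chloro-4-methoxyphenoxy]-4-methylbenzoic acid, via potassium phenolate 18 (not isolated), via aryne 19 (not isolated)
Conditions: 8, KH, THF, 0 °C; then CO2 (1 atm), 18-crown-6, KF (1.5 equiv to 16), 16 (1.3 equiv) added over 2 h, 0 °C to rt; cold aq. HCl (pH 3)
Reagents that add atoms: none
Why: Proposed new method: fluoride attacks the trimethylsilyl group of 16 and triflate leaves, giving aryne 19 with its strained bond between C1' and C2'; the benzyloxy group at C6' withdraws inductively and distorts the aryne so that C2' is the more electrophilic carbon, and potassium phenolate 18 adds there to form the O–C2' bond while the charge is placed at C1', between two oxygens. Because the flask holds no proton donor (phenolate made with KH, THF as solvent, dry KF with 18-crown-6), the C1' anion is captured by dissolved CO2 to form the C1'–carboxylate bond, and acidification releases 20. The closest known reaction types are the three-component coupling of arynes, amines and CO2 to anthranilic acids and the fluoride-induced O-arylation of phenols by silylaryl triflates; the new element is a phenolate as the nucleophile in the CO2-terminated version. No ring closes and no stereocenter forms. Two selectivities are needed: addition at C2' and not C1', secured by the C6' alkoxy group as in other 3-alkoxyarynes, and carboxylation over protonation or cyclisation, secured by the CO2-saturated aprotic medium and by carrying the ring A carboxyl as a CH2OTBS group that offers the anion no carbonyl (an ester there would close a xanthone). An aryne is chosen for this bond because it should accept even the doubly ortho-substituted phenolate 18, which would resist copper-mediated or SNAr etherification. Slow addition of 16 keeps the aryne concentration low so that 18, and not the product carboxylate or fluoride, is its main partner.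

Step 12
Reactants: 20 2-(benzyloxy)-6-[2-(benzyloxy)-6-({[tert-butyl(dimethyl)silyl]oxy}methyl)-3-chloro-4-methoxyphenoxy]-4-methylbenzoic acid
Product: 21 2-(benzyloxy)-6-[2-(benzyloxy)-3-chloro-6-(hydroxymethyl)-4-methoxyphenoxy]-4-methylbenzoic acid
Conditions: TBAF (3 equiv), THF, 0 °C to rt; aq. HCl (pH 3)
Reagents that add atoms: none
Why: Fluoride cleavage of the primary silyl ether; the excess of TBAF allows for the equivalent consumed by the carboxylic acid, and benzyl ethers, aryl chloride and diaryl ether are inert.

Step 13
Reactants: 21 2-(benzyloxy)-6-[2-(benzyloxy)-3-chloro-6-(hydroxymethyl)-4-methoxyphenoxy]-4-methylbenzoic acid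
Product: 22 3-(benzyloxy)-2-[3-(benzyloxy)-2-carboxy-5-methylphenoxy]-4-chloro-5-methoxybenzoic acid
Conditions: TEMPO (cat.), NaClO2, NaOCl (cat.), MeCN/phosphate buffer (pH 6.7), 35 °C
Reagents that add atoms: sodium chlorite NaClO2, [Na+].[O-]Cl=O
Why: TEMPO-catalysed oxidation with NaClO2 as terminal oxidant (oxoammonium oxidation to the aldehyde, chlorite oxidation to the acid) at buffered pH; hypochlorite is kept catalytic to limit ring chlorination, and both phenols are still benzylated.

Step 14
Reactants: 22 3-(benzyloxy)-2-[3-(benzyloxy)-2-carboxy-5-methylphenoxy]-4-chloro-5-methoxybenzoic acid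
Product: 23 2-(2-carboxy-3-hydroxy-5-methylphenoxy)-4-chloro-3-hydroxy-5-methoxybenzoic acid
Conditions: BCl3, C6HMe5, CH2Cl2, −78 to 0 °C; MeOH, H2O
Reagents that add atoms: none
Why: Lewis-acid cleavage of aryl benzyl ethers by BCl3 with pentamethylbenzene as a non-basic trap for the benzyl cation; at low temperature the unchelated C5 methyl ether and the aryl chloride should be untouched, and aqueous work-up hydrolyses the boron carboxylates and phenolates to 23.

## Compound list

1 | 2-chloro-3-methoxyphenol | COc1cccc(O)c1Cl | starting material
2 | 3-chloro-2-hydroxy-4-methoxybenzaldehyde | COc1ccc(C=O)c(O)c1Cl | intermediate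
3 | 2-(benzyloxy)-3-chloro-4-methoxybenzaldehyde | COc1ccc(C=O)c(OCc2ccccc2)c1Cl | intermediate
4 | 2-(benzyloxy)-3-chloro-4-methoxyphenyl formate | COc1ccc(OC=O)c(OCc2ccccc2)c1Cl | intermediate
5 | 2-(benzyloxy)-3-chloro-4-methoxyphenol | COc1ccc(O)c(OCc2ccccc2)c1Cl | intermediate
6 | 3-(benzyloxy)-4-chloro-2-hydroxy-5-methoxybenzaldehyde | COc1cc(C=O)c(O)c(OCc2ccccc2)c1Cl | intermediate
7 | 2-(benzyloxy)-3-chloro-6-(hydroxymethyl)-4-methoxyphenol | COc1cc(CO)c(O)c(OCc2ccccc2)c1Cl | intermediate
8 | 2-(benzyloxy)-6-({[tert-butyl(dimethyl)silyl]oxy}methyl)-3-chloro-4-methoxyphenol | COc1cc(CO[Si](C)(C)C(C)(C)C)c(O)c(OCc2ccccc2)c1Cl | intermediate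
9 | orcinol (5-methylbenzene-1,3-diol) | Cc1cc(O)cc(O)c1 | starting material
10 | 3-(benzyloxy)-5-methylphenol | Cc1cc(O)cc(OCc2ccccc2)c1 | intermediate
11 | 3-(benzyloxy)-5-methylphenyl propan-2-ylcarbamate | Cc1cc(OCc2ccccc2)cc(OC(=O)NC(C)C)c1 | intermediate
12 | 3-(benzyloxy)-5-methylphenyl [tert-butyl(dimethyl)silyl](propan-2-yl)carbamate | Cc1cc(OCc2ccccc2)cc(OC(=O)N(C(C)C)[Si](C)(C)C(C)(C)C)c1 | intermediate
13 | 3-(benzyloxy)-5-methyl-2-(trimethylsilyl)phenyl [tert-butyl(dimethyl)silyl](propan-2-yl)carbamate | Cc1cc(OCc2ccccc2)c([Si](C)(C)C)c(OC(=O)N(C(C)C)[Si](C)(C)C(C)(C)C)c1 | intermediate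
14 | 3-(benzyloxy)-5-methyl-2-(trimethylsilyl)phenyl propan-2-ylcarbamate | Cc1cc(OCc2ccccc2)c([Si](C)(C)C)c(OC(=O)NC(C)C)c1 | intermediate
15 | 3-(benzyloxy)-5-methyl-2-(trimethylsilyl)phenol | Cc1cc(O)c([Si](C)(C)C)c(OCc2ccccc2)c1 | intermediate
16 | 3-(benzyloxy)-5-methyl-2-(trimethylsilyl)phenyl trifluoromethanesulfonate | Cc1cc(OCc2ccccc2)c([Si](C)(C)C)c(OS(=O)(=O)C(F)(F)F)c1 | intermediate
17 | carbon dioxide | O=C=O | starting material
18 | potassium 2-(benzyloxy)-6-({[tert-butyl(dimethyl)silyl]oxy}methyl)-3-chloro-4-methoxyphenolate | [K+].[O-]c1c(CO[Si](C)(C)C(C)(C)C)cc(OC)c(Cl)c1OCc1ccccc1 | intermediate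
19 | 3-(benzyloxy)-5-methylbenzyne (1-(benzyloxy)-5-methyl-2,3-didehydrobenzene) | CC1=CC#CC(OCc2ccccc2)=C1 | intermediate
20 | 2-(benzyloxy)-6-[2-(benzyloxy)-6-({[tert-butyl(dimethyl)silyl]oxy}methyl)-3-chloro-4-methoxyphenoxy]-4-methylbenzoic acid | OC(=O)c1c(OCc2ccccc2)cc(C)cc1Oc1c(CO[Si](C)(C)C(C)(C)C)cc(OC)c(Cl)c1OCc1ccccc1 | intermediate
21 | 2-(benzyloxy)-6-[2-(benzyloxy)-3-chloro-6-(hydroxymethyl)-4-methoxyphenoxy]-4-methylbenzoic acid | OC(=O)c1c(OCc2ccccc2)cc(C)cc1Oc1c(CO)cc(OC)c(Cl)c1OCc1ccccc1 | intermediate
22 | 3-(benzyloxy)-2-[3-(benzyloxy)-2-carboxy-5-methylphenoxy]-4-chloro-5-methoxybenzoic acid | OC(=O)c1c(OCc2ccccc2)cc(C)cc1Oc1c(C(=O)O)cc(OC)c(Cl)c1OCc1ccccc1 | intermediate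
23 | 2-(2-carboxy-3-hydroxy-5-methylphenoxy)-4-chloro-3-hydroxy-5-methoxybenzoic acid | COc1cc(C(=O)O)c(Oc2cc(C)cc(O)c2C(=O)O)c(O)c1Cl | target

## Step count and least certain steps

Total step count: 14. Longest linear sequence: 10 steps (steps 1 to 6 and 11 to 14, from 1 to 23). The ring B branch (steps 7 to 10) has 4 steps and joins at step 11.

Step 11 (the step proposed as new chemistry). Four processes could spoil it:
- protonation of the C1' anion instead of carboxylation, by proton transfer from the benzylic CH2 of ring A or from traces of water;
- reversible carbonation of the phenolate, which lowers its nucleophilicity or diverts the addition through a carbonate oxygen;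
- O-arylation of the product carboxylate by a second aryne;
- premature fluoride cleavage of the silyl ether.

The fallback uses known chemistry, sets out from 8 and 16 and comes back at 20. Compounds 8 and 16 are combined with CsF in MeCN at room temperature without CO2. This is the established fluoride-induced O-arylation of phenols by silylaryl triflates, in which the phenol and the solvent protonate C1'. It should give the diaryl ether tert-butyl({3-(benzyloxy)-2-[3-(benzyloxy)-5-methylphenoxy]-4-chloro-5-methoxyphenyl}methoxy)dimethylsilane F1 with the same site selectivity. F1 is then lithiated with n-BuLi and TMEDA in THF at −78 to −20 °C at C1', the carbon between the benzyloxy and aryloxy oxygens (directed ortho-metalation of a 1,3-dioxygenated arene). The aryllithium is quenched with CO2 to give 20.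

Step 9. Deprotonation at the benzylic CH2 of the benzyl ether, followed by [1,2]-Wittig rearrangement, could compete with ring lithiation. Incomplete N-silylation would open the way to an anionic Fries shift of the carbamoyl group. The fallback avoids a slow deprotonation altogether; it sets out from 9 and comes back at 16, replacing steps 7 to 10.
- Iodination of 9 with I2 and NaHCO3 in water at 0 °C should give 2-iodo-5-methylbenzene-1,3-diol F2, the position between the hydroxyls being expected by analogy with resorcinol under these conditions.
- Mono-benzylation (BnBr, K2CO3, acetone) gives 3-(benzyloxy)-2-iodo-5-methylphenol F3.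
- Silylation with HN(SiMe3)2 in THF at reflux gives [3-(benzyloxy)-2-iodo-5-methylphenoxy](trimethyl)silane F4.
- n-BuLi in THF at −100 °C effects iodine–lithium exchange, which is much faster than benzylic deprotonation. A retro-Brook shift of silicon from oxygen to carbon follows and gives 15 as its lithium phenolate.
- Tf2O added to the same flask converts the phenolate into 16.

Step 4. The reacting carbon is meta to both alkoxy groups and para to chlorine, and the ortho benzyloxy oxygen can chelate magnesium. Formylation may therefore be slow, and prolonged heating invites O-alkylation of the phenol by formaldehyde-derived species. The fallback sets out from 5 and comes back at 7, so that 6 and step 5 are bypassed. Compound 5 is heated with PhB(OH)2, (CH2O)n and catalytic propanoic acid in toluene with removal of water. The boron-templated ortho-hydroxymethylation should give 8-(benzyloxy)-7-chloro-6-methoxy-2-phenyl-4H-1,3,2-benzodioxaborinine F5. Transesterification with propane-1,3-diol in THF at room temperature releases 7.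

Step 13. The catalytic hypochlorite could chlorinate ring B at C3' or C5', or the oxidation could stop at the aldehyde. The fallback sets out from 21 and comes back at 22. Dess–Martin periodinane with NaHCO3 in CH2Cl2 gives 2-(benzyloxy)-6-[2-(benzyloxy)-3-chloro-6-formyl-4-methoxyphenoxy]-4-methylbenzoic acid F6. Pinnick oxidation (NaClO2, NaH2PO4, 2-methylbut-2-ene, t-BuOH/H2O) follows, in which the alkene scavenges the hypochlorous acid as it forms, and gives 22.

Further compounds

F1 | step 11 | tert-butyl({3-(benzyloxy)-2-[3-(benzyloxy)-5-methylphenoxy]-4-chloro-5-methoxyphenyl}methoxy)dimethylsilane | Cc1cc(OCc2ccccc2)cc(Oc2c(CO[Si](C)(C)C(C)(C)C)cc(OC)c(Cl)c2OCc2ccccc2)c1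
F2 | step 9 | 2-iodo-5-methylbenzene-1,3-diol | Cc1cc(O)c(I)c(O)c1
F3 | step 9 | 3-(benzyloxy)-2-iodo-5-methylphenol | Cc1cc(O)c(I)c(OCc2ccccc2)c1
F4 | step 9 | [3-(benzyloxy)-2-iodo-5-methylphenoxy](trimethyl)silane | Cc1cc(O[Si](C)(C)C)c(I)c(OCc2ccccc2)c1
F5 | step 4 | 8-(benzyloxy)-7-chloro-6-methoxy-2-phenyl-4H-1,3,2-benzodioxaborinine | COc1cc2COB(Oc2c(OCc2ccccc2)c1Cl)c1ccccc1
F6 | step 13 | 2-(benzyloxy)-6-[2-(benzyloxy)-3-chloro-6-formyl-4-methoxyphenoxy]-4-methylbenzoic acid | OC(=O)c1c(OCc2ccccc2)cc(C)cc1Oc1c(C=O)cc(OC)c(Cl)c1OCc1ccccc1
A1 | alternative 1 | methyl 4-chloro-3-hydroxy-5-methoxy-2-[(2,2,7-trimethyl-4-oxo-4H-1,3-benzodioxin-5-yl)oxy]benzoate | COC(=O)c1cc(OC)c(Cl)c(O)c1Oc1cc(C)cc2OC(C)(C)OC(=O)c12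
A2 | alternative 1 | 5-({(1Z)-3-chloro-4,4-dimethoxy-2-[(trimethylsilyl)oxy]buta-1,3-dien-1-yl}oxy)-2,2,7-trimethyl-4H-1,3-benzodioxin-4-one | COC(OC)=C(Cl)/C(O[Si](C)(C)C)=C/Oc1cc(C)cc2OC(C)(C)OC(=O)c12
A3 | alternative 1 | methyl (2E)-3-nitroprop-2-enoate | COC(=O)/C=C/[N+](=O)[O-]
A4 | alternative 2 | methyl trans-2-[3-(benzyloxy)-2-(1,3-dioxolan-2-yl)-5-methylphenoxy]-3,5-dioxocyclohexane-1-carboxylate (racemic, one enantiomer drawn) | COC(=O)[C@@H]1CC(=O)CC(=O)[C@H]1Oc1cc(C)cc(OCc2ccccc2)c1C1OCCO1
A5 | alternative 2 | methyl [3-(benzyloxy)-2-(1,3-dioxolan-2-yl)-5-methylphenoxy]acetate | COC(=O)COc1cc(C)cc(OCc2ccccc2)c1C1OCCO1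
A6 | alternative 2 | methyl (2E)-4-oxopent-2-enoate | COC(=O)/C=C/C(C)=O
A7 | alternative 3 | 3-[2-(benzyloxy)-6-({[tert-butyl(dimethyl)silyl]oxy}methyl)-3-chloro-4-methoxyphenoxy]-2-({[tert-butyl(dimethyl)silyl]oxy}methyl)-5-methylphenol | Cc1cc(O)c(CO[Si](C)(C)C(C)(C)C)c(Oc2c(CO[Si](C)(C)C(C)(C)C)cc(OC)c(Cl)c2OCc2ccccc2)c1
A8 | alternative 3 | 3-methylcyclobut-2-en-1-one | CC1=CC(=O)C1
A9 | alternative 3 | tert-butyl{[3-(benzyloxy)-2-({3-[(tert-butyldimethylsilyl)oxy]prop-1-yn-1-yl}oxy)-4-chloro-5-methoxyphenyl]methoxy}dimethylsilane | COc1cc(CO[Si](C)(C)C(C)(C)C)c(OC#CCO[Si](C)(C)C(C)(C)C)c(OCc2ccccc2)c1Cl
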